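**Strategy.** The route rests on cutting the hexaprenyl chain (numbered C1′ at the benzylic carbon) at the C9′–C10′ single bond, the sp3–sp2 link between the second and third prenyl units. The key step exploits the 1,5-diene C6′=C7′–C8′–C9′–C10′=C11′: C9′ is homoallylic, so it is unmasked from a conjugated C6′=C7′–C8′=C9′ diene by terminal 9-BBN hydroboration and joined, in the same flask, by B-alkyl Suzuki–Miyaura coupling to a C19 (E)-alkenyl iodide made by zirconium-catalysed methylalumination of a farnesyl-derived alkyne. The precursor is thus a geranyl-derived aryl triene, with the hexasubstituted benzene ring masked as its tetramethyl ether, plus the iodide; oxidation and reduction then reveal the quinol.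

Key step: step 6

Remark: the side chain is numbered C1′ (benzylic) to C24′. Ubiquinol-6 is air-sensitive, so it is made last from the stable quinone under argon with degassed solvents. Compounds 1, 2, 9 and 10 are taken as commercial.

**Step 1**
Reactants: 1 2,3,4,5-tetramethoxytoluene; 2 geranyl bromide
Product: 5 1-[(2E)-3,7-dimethylocta-2,6-dien-1-yl]-2,3,4,5-tetramethoxy-6-methylbenzene, via aryllithium 3 (not isolated), via arylcopper 4 (not isolated)
Conditions: n-BuLi, TMEDA, THF, 0 °C; CuBr·SMe2, −78 → −40 °C; then 2, −40 → 0 °C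
Reagents that add atoms: none
Why: Directed ortho-lithiation at the only free ring position (next to a methoxy group), transmetalation to copper and SN2 allylic substitution of the primary bromide by the arylcopper should give the C-geranyl arene with the 2′E alkene intact; no stereocentre is formed.

**Step 2**
Reactants: 5 1-[(2E)-3,7-dimethylocta-2,6-dien-1-yl]-2,3,4,5-tetramethoxy-6-methylbenzene
Product: 7 (2E,6E)-2,6-dimethyl-8-(2,3,4,5-tetramethoxy-6-methylphenyl)octa-2,6-dienal, via E-allylic alcohol 6 (not isolated)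
Conditions: SeO2 (cat.), t-BuOOH, salicylic acid (cat.), CH2Cl2, 0 °C → rt; filtration, then MnO2, CH2Cl2, rt
Reagents that add atoms: SeO2, O=[Se]=O (oxygen carrier); t-BuOOH, CC(C)(C)OO (terminal oxygen source)
Why: Selenium dioxide allylic oxidation (ene reaction, then [2,3]-sigmatropic shift) should attack the E-methyl group of the more accessible terminal trisubstituted alkene and give the 6′E allylic alcohol, and MnO2 oxidation of the crude alcohol/aldehyde mixture should converge it on the enal.

**Step 3**
Reactants: 7 (2E,6E)-2,6-dimethyl-8-(2,3,4,5-tetramethoxy-6-methylphenyl)octa-2,6-dienal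
Product: 8 1-[(2E,6E)-3,7-dimethylnona-2,6,8-trien-1-yl]-2,3,4,5-tetramethoxy-6-methylbenzene
Conditions: Ph3PCH3Br, KOt-Bu, THF, 0 °C; then 7, −78 °C → rt
Reagents that add atoms: methyltriphenylphosphonium bromide, C[P+](c1ccccc1)(c1ccccc1)c1ccccc1.[Br-]
Why: Wittig methylenation of the enal with the non-stabilised ylide should turn C8′H=O into the terminal vinyl group C8′=C9′ without touching the trisubstituted alkenes.

**Step 4**
Reactants: 9 (2E,6E)-farnesyl bromide; 10 1-(trimethylsilyl)propyne
Product: 13 (5E,9E)-6,10,14-trimethylpentadeca-5,9,13-trien-1-yne, via lithiated silylpropyne 11 (not isolated), via silyl enyne 12 (not isolated)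
Conditions: 10, n-BuLi, THF, −78 → −20 °C; 9, −78 °C → rt; then K2CO3, MeOH, rt
Reagents that add atoms: none
Why: The propargylic lithium reagent should alkylate at its CH2 terminus (the silyl group disfavours the allenyl pathway) by SN2 displacement of the primary allylic bromide, and basic methanolysis should then cleave the C(sp)–Si bond to the terminal alkyne.

**Step 5**
Reactants: 13 (5E,9E)-6,10,14-trimethylpentadeca-5,9,13-trien-1-yne
Product: 15 (1E,5E,9E)-1-iodo-2,6,10,14-tetramethylpentadeca-1,5,9,13-tetraene, via alkenylalane 14 (not isolated)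
Conditions: Me3Al, Cp2ZrCl2 (0.25 equiv), CH2Cl2, 0 °C → rt; then I2, THF, −30 → 0 °C
Reagents that add atoms: trimethylaluminium, C[Al](C)C; iodine, II
Why: Zirconium-catalysed methylalumination of the terminal alkyne is a syn carbometalation that puts methyl on the internal carbon and aluminium on the terminal carbon, and iodinolysis of the C–Al bond with retention should give the (E)-alkenyl iodide while the trisubstituted alkenes stay inert.

**Step 6**
Reactants: 8 1-[(2E,6E)-3,7-dimethylnona-2,6,8-trien-1-yl]-2,3,4,5-tetramethoxy-6-methylbenzene; 15 (1E,5E,9E)-1-iodo-2,6,10,14-tetramethylpentadeca-1,5,9,13-tetraene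
Product: 17 1-[(2E,6E,10E,14E,18E)-3,7,11,15,19,23-hexamethyltetracosa-2,6,10,14,18,22-hexaen-1-yl]-2,3,4,5-tetramethoxy-6-methylbenzene, via B-alkyl-9-BBN borane 16 (not isolated)
Conditions: 8, 9-BBN (0.5 M in THF), THF, 0 °C → rt; then 15, PdCl2(dppf)·CH2Cl2 (5 mol %), AsPh3, 3 M aq. Cs2CO3, DMF, rt, dark
Reagents that add atoms: none
Why: 9-BBN adds syn and anti-Markovnikov to the monosubstituted C8′=C9′ terminus of the conjugated diene and places boron on C9′ (borane 16); aqueous base then forms a borate whose primary alkyl group transmetalates to the alkenylpalladium iodide formed by oxidative addition of 15 to zerovalent palladium, and reductive elimination forges the C9′–C10′ bond. The closest known reaction type is the B-alkyl Suzuki–Miyaura coupling of an alkyl-9-BBN with an alkenyl iodide, run as a one-pot hydroboration/coupling. No ring is closed and no stereocentre is formed; the 10′E geometry is carried over from 15 because oxidative addition and reductive elimination proceed with retention, and the 6′E geometry of 8 is not touched. The step needs hydroboration of one alkene out of three in 8, which the bulk of 9-BBN should secure (terminal vinyl against trisubstituted alkenes; 15 is added only after the borane has been consumed). It also needs reductive elimination to outrun β-hydride elimination of the homoallylic alkylpalladium, which the wide-bite-angle dppf ligand with AsPh3 and a strongly basic aqueous phase should secure.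

**Step 7**
Reactants: 17 1-[(2E,6E,10E,14E,18E)-3,7,11,15,19,23-hexamethyltetracosa-2,6,10,14,18,22-hexaen-1-yl]-2,3,4,5-tetramethoxy-6-methylbenzene
Product: 18 ubiquinone-6
Conditions: (NH4)2Ce(NO3)6 (2.5 equiv), MeCN/CH2Cl2/H2O, 0 °C
Reagents that add atoms: water, O
Why: Oxidative demethylation by tetravalent cerium should convert the only para-related pair of methoxy groups (those next to the methyl group and to the side chain) into the 1,4-benzoquinone carbonyls, with water supplying the carbonyl oxygens and the electron-rich arene reacting much faster than the isolated alkenes.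

**Step 8**
Reactants: 18 ubiquinone-6
Product: 19 ubiquinol-6
Conditions: Na2S2O4 (excess), degassed Et2O/H2O, rt, argon
Reagents that add atoms: none
Why: Dithionite reduction of the benzoquinone to the hydroquinone is a two-electron, two-proton transfer that should leave the all-E polyene untouched.

**Compound list**

1 | 2,3,4,5-tetramethoxytoluene | COc1cc(C)c(OC)c(OC)c1OC | starting material
2 | geranyl bromide, (2E)-1-bromo-3,7-dimethylocta-2,6-diene | BrC/C=C(\C)CCC=C(C)C | starting material
3 | (2,3,4,5-tetramethoxy-6-methylphenyl)lithium | COc1c(OC)c(OC)c(C)c([Li])c1OC | intermediate (not isolated)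
4 | (2,3,4,5-tetramethoxy-6-methylphenyl)copper | COc1c(OC)c(OC)c(C)c([Cu])c1OC | intermediate (not isolated)
5 | 1-[(2E)-3,7-dimethylocta-2,6-dien-1-yl]-2,3,4,5-tetramethoxy-6-methylbenzene | COc1c(OC)c(OC)c(C)c(C/C=C(\C)CCC=C(C)C)c1OC | intermediate
6 | (2E,6E)-2,6-dimethyl-8-(2,3,4,5-tetramethoxy-6-methylphenyl)octa-2,6-dien-1-ol | COc1c(OC)c(OC)c(C)c(C/C=C(\C)CC/C=C(\C)CO)c1OC | intermediate (not isolated)
7 | (2E,6E)-2,6-dimethyl-8-(2,3,4,5-tetramethoxy-6-methylphenyl)octa-2,6-dienal | COc1c(OC)c(OC)c(C)c(C/C=C(\C)CC/C=C(\C)C=O)c1OC | intermediate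
8 | 1-[(2E,6E)-3,7-dimethylnona-2,6,8-trien-1-yl]-2,3,4,5-tetramethoxy-6-methylbenzene | COc1c(OC)c(OC)c(C)c(C/C=C(\C)CC/C=C(\C)C=C)c1OC | intermediate
9 | (2E,6E)-farnesyl bromide | BrC/C=C(\C)CC/C=C(\C)CCC=C(C)C | starting material
10 | 1-(trimethylsilyl)propyne | CC#C[Si](C)(C)C | starting material
11 | 3-lithio-1-(trimethylsilyl)propyne | [Li]CC#C[Si](C)(C)C | intermediate (not isolated)
12 | trimethyl[(5E,9E)-6,10,14-trimethylpentadeca-5,9,13-trien-1-yn-1-yl]silane | C[Si](C)(C)C#CCC/C=C(\C)CC/C=C(\C)CCC=C(C)C | intermediate (not isolated)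
13 | (5E,9E)-6,10,14-trimethylpentadeca-5,9,13-trien-1-yne | C#CCC/C=C(\C)CC/C=C(\C)CCC=C(C)C | intermediate
14 | dimethyl[(1E,5E,9E)-2,6,10,14-tetramethylpentadeca-1,5,9,13-tetraen-1-yl]alane | C[Al](C)/C=C(\C)CC/C=C(\C)CC/C=C(\C)CCC=C(C)C | intermediate (not isolated)
15 | (1E,5E,9E)-1-iodo-2,6,10,14-tetramethylpentadeca-1,5,9,13-tetraene | I/C=C(\C)CC/C=C(\C)CC/C=C(\C)CCC=C(C)C | intermediate
16 | 9-[(3E,7E)-3,7-dimethyl-9-(2,3,4,5-tetramethoxy-6-methylphenyl)nona-3,7-dien-1-yl]-9-borabicyclo[3.3.1]nonane | COc1c(OC)c(OC)c(C)c(C/C=C(\C)CC/C=C(\C)CCB2C3CCCC2CCC3)c1OC | intermediate (not isolated)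
17 | 1-[(2E,6E,10E,14E,18E)-3,7,11,15,19,23-hexamethyltetracosa-2,6,10,14,18,22-hexaen-1-yl]-2,3,4,5-tetramethoxy-6-methylbenzene | COc1c(OC)c(OC)c(C)c(C/C=C(\C)CC/C=C(\C)CC/C=C(\C)CC/C=C(\C)CC/C=C(\C)CCC=C(C)C)c1OC | intermediate
18 | ubiquinone-6, 2-[(2E,6E,10E,14E,18E)-3,7,11,15,19,23-hexamethyltetracosa-2,6,10,14,18,22-hexaen-1-yl]-5,6-dimethoxy-3-methylcyclohexa-2,5-diene-1,4-dione | COC1=C(OC)C(=O)C(C/C=C(\C)CC/C=C(\C)CC/C=C(\C)CC/C=C(\C)CC/C=C(\C)CCC=C(C)C)=C(C)C1=O | intermediate
19 | ubiquinol-6, 2-[(2E,6E,10E,14E,18E)-3,7,11,15,19,23-hexamethyltetracosa-2,6,10,14,18,22-hexaen-1-yl]-5,6-dimethoxy-3-methylbenzene-1,4-diol | COc1c(O)c(C)c(C/C=C(\C)CC/C=C(\C)CC/C=C(\C)CC/C=C(\C)CC/C=C(\C)CCC=C(C)C)c(O)c1OC | target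

**Step count and risks**

Total step count: 8. Longest linear sequence: 6 steps (steps 1, 2, 3, 6, 7, 8 from compound 1); the iodide branch (steps 4 and 5) has 2 steps.

The three steps most likely to fail:

1. Step 6. Transmetalation of the bulky borate may be slow, so that β-hydride elimination or protodeboronation at the homoallylic chain end competes and the coupling stalls. The fallback is a Negishi alkyl–alkenyl coupling through a purified homoallylic zinc reagent; it sets out from 8 and comes back at 17. Hydroboration of 8 with 9-BBN and oxidation with NaOH/H2O2 should give (3E,7E)-3,7-dimethyl-9-(2,3,4,5-tetramethoxy-6-methylphenyl)nona-3,7-dien-1-ol F1, which can be freed of regioisomers by chromatography. An Appel reaction (I2, PPh3, imidazole) should give 1-[(2E,6E)-9-iodo-3,7-dimethylnona-2,6-dien-1-yl]-2,3,4,5-tetramethoxy-6-methylbenzene F2. Iodine–lithium exchange with t-BuLi at −78 °C and transmetalation with ZnBr2 should give bromo[(3E,7E)-3,7-dimethyl-9-(2,3,4,5-tetramethoxy-6-methylphenyl)nona-3,7-dien-1-yl]zinc F3. Coupling of F3 with 15 under PdCl2(dppf) catalysis in THF should again form the C9′–C10′ bond with retention and give 17.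

2. Step 2. The ene step may also attack the allylic positions of the internal C2′=C3′ alkene (C4′ or the doubly activated benzylic C1′), and over-oxidation may occur, so that the terminal E-methyl group is not functionalised cleanly. The fallback builds the enal by cleaving the terminal alkene and re-olefinating; it sets out from 5 and comes back at 7. NBS in aqueous THF at 0 °C should convert the terminal alkene into the racemic bromohydrin (6E)-3-bromo-2,6-dimethyl-8-(2,3,4,5-tetramethoxy-6-methylphenyl)oct-6-en-2-ol F4. K2CO3 in MeOH should close it to the racemic epoxide 2,2-dimethyl-3-[(3E)-3-methyl-5-(2,3,4,5-tetramethoxy-6-methylphenyl)pent-3-en-1-yl]oxirane F5. H5IO6 in THF/H2O should cleave F5 to (4E)-4-methyl-6-(2,3,4,5-tetramethoxy-6-methylphenyl)hex-4-enal F6 and acetone. An E-selective Wittig reaction of F6 with the stabilised ylide 2-(triphenylphosphoranylidene)propanal in hot toluene should then give 7.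

3. Step 1. Deprotonation may take place at the ring methyl group instead of the ring C–H, and the arylcopper may attack the allylic bromide at its tertiary terminus (SN2′) or erode the 2′E geometry. The fallback forms C1′–C2′ instead of the aryl–C1′ bond, by a benzyl–alkenyl cross-coupling; it sets out from 1 and 11 and comes back at 5. Chloromethylation of 1 (paraformaldehyde, conc. HCl) should give 1-(chloromethyl)-2,3,4,5-tetramethoxy-6-methylbenzene F7. Alkylation of 11 with commercial prenyl bromide should give trimethyl(6-methylhept-5-en-1-yn-1-yl)silane F8, and K2CO3/MeOH should give 6-methylhept-5-en-1-yne F9. Methylalumination of F9 (Me3Al, Cp2ZrCl2 cat.) should give [(1E)-2,6-dimethylhepta-1,5-dien-1-yl]dimethylalane F10. Coupling of F10 with F7 under catalysis by zerovalent nickel (from NiCl2(PPh3)2 and n-BuLi, THF, rt) should give 5, with the 2′E geometry fixed by the syn carbometalation.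

**Further compounds**

F1 | step 6 | (3E,7E)-3,7-dimethyl-9-(2,3,4,5-tetramethoxy-6-methylphenyl)nona-3,7-dien-1-ol | COc1c(OC)c(OC)c(C)c(C/C=C(\C)CC/C=C(\C)CCO)c1OC
F2 | step 6 | 1-[(2E,6E)-9-iodo-3,7-dimethylnona-2,6-dien-1-yl]-2,3,4,5-tetramethoxy-6-methylbenzene | COc1c(OC)c(OC)c(C)c(C/C=C(\C)CC/C=C(\C)CCI)c1OC
F3 | step 6 | bromo[(3E,7E)-3,7-dimethyl-9-(2,3,4,5-tetramethoxy-6-methylphenyl)nona-3,7-dien-1-yl]zinc | COc1c(OC)c(OC)c(C)c(C/C=C(\C)CC/C=C(\C)CC[Zn]Br)c1OC
F4 | step 2 | (6E)-3-bromo-2,6-dimethyl-8-(2,3,4,5-tetramethoxy-6-methylphenyl)oct-6-en-2-ol (racemic) | COc1c(OC)c(OC)c(C)c(C/C=C(\C)CCC(Br)C(C)(C)O)c1OC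
F5 | step 2 | 2,2-dimethyl-3-[(3E)-3-methyl-5-(2,3,4,5-tetramethoxy-6-methylphenyl)pent-3-en-1-yl]oxirane (racemic) | COc1c(OC)c(OC)c(C)c(C/C=C(\C)CCC2OC2(C)C)c1OC
F6 | step 2 | (4E)-4-methyl-6-(2,3,4,5-tetramethoxy-6-methylphenyl)hex-4-enal | COc1c(OC)c(OC)c(C)c(C/C=C(\C)CCC=O)c1OC
F7 | step 1 | 1-(chloromethyl)-2,3,4,5-tetramethoxy-6-methylbenzene | COc1c(OC)c(OC)c(C)c(CCl)c1OC
F8 | step 1 | trimethyl(6-methylhept-5-en-1-yn-1-yl)silane | C[Si](C)(C)C#CCCC=C(C)C
F9 | step 1 | 6-methylhept-5-en-1-yne | C#CCCC=C(C)C
F10 | step 1 | [(1E)-2,6-dimethylhepta-1,5-dien-1-yl]dimethylalane | C[Al](C)/C=C(\C)CCC=C(C)C
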